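The route rests on disconnecting the C8'–C7' bond of the tetrahydrofuran ring C8'–C8–C9–O–C7', which carries the syringyl-type aryl group on the concave face. A rhodium carbenoid generated at C8' of a trans-4,5-disubstituted α-diazo-γ-butyrolactone inserts into the benzylic, ether-activated C7'–H bond of a simple benzyl ether lying 1,5 to it. This one operation closes the ring last and sets C8' (cis fusion) and C7' (endo aryl, an epi configuration that acid equilibration cannot deliver selectively). The lactone comes from an Evans succinate aldol that fixes C7 and C8; its carbonyl is then reduced to CH2, and the threo-arylglycerol aryl ether is built on the freed phenol by a second Evans aldol.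

Key step: step 10

Remark on the chemistry: lignan locants are used. C7/C8/C9 belong to the guaiacyl C3 unit and C7'/C8'/C9' to the syringyl C3 unit of the furofuran (rings C7–O–C9'–C8'–C8 and C7'–O–C9–C8–C8'); C7''/C8''/C9'' belong to the glycerol unit. The target is read as (7R,8S,7'S,8'S,7''R,8''R), guaiacyl exo, syringyl endo, side chain threo. Abbreviations: ArG = 4-(benzyloxy)-3-methoxyphenyl; ArS = 3,5-dimethoxy-4-[(triisopropylsilyl)oxy]phenyl. Compound 25 is assumed to be commercial.

Step 1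
Reactants: 1 (R)-4-benzyl-1,3-oxazolidin-2-one; 2 methyl 4-chloro-4-oxobutanoate
Product: 3 methyl 4-[(4R)-4-benzyl-2-oxo-1,3-oxazolidin-3-yl]-4-oxobutanoate
Conditions: n-BuLi, THF, −78 °C; then 2, −78 → 0 °C
Reagents that add atoms: none
Why: N-acylation of the lithiated oxazolidinone by the acid chloride is the standard entry to Evans imides and touches neither the ester nor the stereocentre.

Step 2
Reactants: 3 succinate imide; 4 4-(benzyloxy)-3-methoxybenzaldehyde
Product: 6 (4R)-4-benzyl-3-{[(2R,3R)-2-ArG-5-oxooxolan-3-yl]carbonyl}-1,3-oxazolidin-2-one (4,5-trans lactone imide), via syn-aldol adduct 5 (not isolated)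
Conditions: Bu2BOTf, i-Pr2NEt, CH2Cl2, 0 °C; 4, −78 → 0 °C; pH 7 buffer, MeOH, H2O2; then PPTS (cat.), CH2Cl2, rt
Reagents that add atoms: none
Why: Evans syn-aldol, in which the Z-boron enolate formed at the imide α-CH2 adds through a Zimmerman–Traxler chair on the face away from the auxiliary benzyl group, setting C7 (R) and C8 (the later 8S centre), after which the new hydroxyl lactonises onto the methyl ester to give the trans lactone.

Step 3
Reactants: 6 lactone imide
Product: 8 (2R,3R)-2-ArG-5-oxooxolane-3-carboxylic acid, via peroxy acid 7 (not isolated)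
Conditions: LiOH, H2O2, THF–H2O, 0 °C; Na2SO3; then HCl to pH 2
Reagents that add atoms: hydrogen peroxide (acting as LiOOH), OO
Why: Evans auxiliary cleavage, in which hydroperoxide attacks the exocyclic imide carbonyl selectively, sulfite reduces the peroxy acid and acidification recloses any lactone opened by hydroxide, so neither stereocentre is touched.

Step 4
Reactants: 8 lactone acid
Product: 9 (4S,5R)-5-ArG-4-(hydroxymethyl)oxolan-2-one
Conditions: BH3·SMe2, THF, 0 °C → rt; aqueous work-up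
Reagents that add atoms: none
Why: chemoselective borane reduction of a carboxylic acid (through the acyloxyborane) in the presence of the less reactive γ-lactone.

Step 5
Reactants: 10 4-hydroxy-3,5-dimethoxybenzaldehyde (syringaldehyde)
Product: 11 3,5-dimethoxy-4-[(triisopropylsilyl)oxy]benzaldehyde
Conditions: TIPSCl, imidazole, DMAP (cat.), DMF, rt → 40 °C
Reagents that add atoms: triisopropylsilyl chloride, CC(C)[Si](Cl)(C(C)C)C(C)C
Why: O-silylation of the phenol gives a bulky aryl silyl ether that should survive base, hydride, Lewis acid and carbenoid steps and later leave with fluoride.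

Step 6
Reactants: 11 silylated aldehyde
Product: 12 {3,5-dimethoxy-4-[(triisopropylsilyl)oxy]phenyl}methanol
Conditions: NaBH4, MeOH–THF, 0 °C
Reagents that add atoms: none
Why: borohydride reduction of an aryl aldehyde to the benzylic alcohol, with the aryl silyl ether inert.

Step 7
Reactants: 12 benzylic alcohol
Product: 13 3,5-dimethoxy-4-[(triisopropylsilyl)oxy]benzyl 2,2,2-trichloroacetimidate
Conditions: Cl3CCN, DBU (cat.), CH2Cl2, 0 °C; used without storage
Reagents that add atoms: trichloroacetonitrile, ClC(Cl)(Cl)C#N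
Why: base-catalysed addition of the alcohol to the nitrile gives the trichloroacetimidate, a benzyl donor that needs only catalytic acid.

Step 8
Reactants: 9 hydroxymethyl lactone; 13 trichloroacetimidate
Product: 14 (4S,5R)-5-ArG-4-{[(ArS-methyl)oxy]methyl}oxolan-2-one
Conditions: CSA (10 mol %), 4 Å MS, CH2Cl2, 0 °C → rt
Reagents that add atoms: none
Why: acid-catalysed trichloroacetimidate benzylation, in which the protonated imidate ionises to the stabilised benzylic cation that the primary alcohol captures, avoiding alkoxide conditions that would translactonise 9.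

Step 9
Reactants: 14 benzyl ether lactone
Product: 16 (4S,5R)-5-ArG-3-diazo-4-{[(ArS-methyl)oxy]methyl}oxolan-2-one, via trifluoroacetyl lactone 15 (not isolated)
Conditions: LiHMDS, THF, −78 °C; CF3CO2CH2CF3, −78 °C; aq. HCl wash; then MsN3, Et3N, H2O (1 equiv), MeCN, rt
Reagents that add atoms: methanesulfonyl azide, CS(=O)(=O)N=[N+]=[N-]; 2,2,2-trifluoroethyl trifluoroacetate, O=C(OCC(F)(F)F)C(F)(F)F (its CF3CO group appears only in 15)
Why: detrifluoroacetylative diazo transfer (Regitz type), in which the lactone enolate is C-acylated and the activated 1,3-dicarbonyl then transfers its trifluoroacetyl group to the sulfonyl azide while accepting N2, with C8 and C7 untouched.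

Step 10
Reactants: 16 diazo lactone
Product: 17 (3R,3aS,6S,6aR)-3-ArG-6-ArS-tetrahydro-1H,3H-furo[3,4-c]furan-1-one (cis-fused furofuranone; ArG exo, ArS endo)
Conditions: Rh2(OAc)4 (2 mol %), CH2Cl2, reflux, slow addition of 16 at high dilution
Reagents that add atoms: none
Why: Rh2(OAc)4 converts the diazo lactone, with loss of N2, into an electrophilic acceptor carbenoid at C8', which inserts in a concerted three-centre transition state into the hydridic C7'–H bond, activated by both the ether oxygen and the electron-rich aryl ring. The closest known reaction type is the intramolecular Rh-carbenoid 1,5-C–H insertion of α-diazo-γ-butyrolactones bearing benzyl ethers, an established entry to endo,exo-furofuranones. The ring C8'–C8–C9–O–C7' is closed by C–C bond formation in the 1,5-insertion mode (five-membered ring, six-centre transition state counting the migrating hydrogen). C8' is controlled by the tether: the C9 arm on the existing C8 centre can reach only one lactone face, which enforces the cis ring fusion. C7' is set kinetically: the aryl group turns away from the dirhodium tetracarboxylate core and lies over the concave lactone face, which gives the endo aryl group (7'S). The step needs 1,5-insertion to win over 1,2-hydride shift from C8, addition to the aromatic rings and oxonium ylide formation; the doubly activated C–H bond, the five-ring geometry and the low stationary concentration of carbenoid should secure this.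

Step 11
Reactants: 17 furofuranone
Product: 18 (3R,3aS,6S,6aR)-3-ArG-6-ArS-tetrahydro-1H,3H-furo[3,4-c]furan-1-ol (lactol, both anomers)
Conditions: DIBAL-H (1.1 equiv), CH2Cl2, −78 °C; Rochelle salt
Reagents that add atoms: none
Why: partial reduction of a lactone to the lactol, the tetrahedral aluminium hemiacetal being stable at −78 °C, so the ring stays closed and no stereocentre of the skeleton is touched.

Step 12
Reactants: 18 lactol
Product: 19 (1S,3aS,4R,6aS)-4-ArG-1-ArS-tetrahydro-1H,3H-furo[3,4-c]furan (7R,8S,7'S,8'S)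
Conditions: Et3SiH, BF3·OEt2, CH2Cl2, −78 → −50 °C; Et3N, then aq. NaHCO3
Reagents that add atoms: none
Why: ionic hydrogenation of a lactol, in which BF3 ionises the anomeric C9'–OH to the cyclic oxocarbenium ion that silane reduces to CH2, the low temperature keeping the benzylic C7–O and C7'–O bonds un-ionised so that the endo aryl group is not epimerised.

Step 13
Reactants: 19 silyl-protected furofuran
Product: 20 4-{(1S,3aS,4R,6aS)-4-ArG-tetrahydro-1H,3H-furo[3,4-c]furan-1-yl}-2,6-dimethoxyphenol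
Conditions: TBAF, AcOH (1:1), THF, 0 °C
Reagents that add atoms: none
Why: fluoride-mediated cleavage of the aryl silyl ether under buffered conditions frees only the syringyl phenol, the benzyl ether being inert.

Step 14
Reactants: 21 (S)-4-benzyl-1,3-oxazolidin-2-one; 22 bromoacetyl bromide
Product: 23 (4S)-4-benzyl-3-(bromoacetyl)-1,3-oxazolidin-2-one
Conditions: n-BuLi, THF, −78 °C; then 22, −78 → 0 °C
Reagents that add atoms: none
Why: N-acylation of the lithiated oxazolidinone at the acyl bromide, which reacts far faster than the alkyl bromide.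

Step 15
Reactants: 20 furofuran phenol; 23 bromoacetyl imide
Product: 24 (4S)-4-benzyl-3-[(4-{(1S,3aS,4R,6aS)-4-ArG-tetrahydro-1H,3H-furo[3,4-c]furan-1-yl}-2,6-dimethoxyphenoxy)acetyl]-1,3-oxazolidin-2-one
Conditions: K2CO3, acetone, rt
Reagents that add atoms: none
Why: Williamson ether synthesis, the hindered phenoxide displacing bromide in a fast SN2 reaction at the carbonyl-activated carbon.

Step 16
Reactants: 24 aryloxyacetyl imide; 25 4-(benzyloxy)-3,5-dimethoxybenzaldehyde
Product: 26 (4S)-4-benzyl-3-[(2S,3R)-3-[4-(benzyloxy)-3,5-dimethoxyphenyl]-3-hydroxy-2-(aryloxy)propanoyl]-1,3-oxazolidin-2-one (aryloxy = the phenoxy residue of 20)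
Conditions: Bu2BOTf, i-Pr2NEt, CH2Cl2, −78 → 0 °C; 25, −78 → 0 °C; pH 7 buffer, MeOH, H2O2, 0 °C
Reagents that add atoms: none
Why: Evans syn-aldol of an α-aryloxyacetyl imide, in which the chelated boron enolate reacts through a Zimmerman–Traxler chair on the face away from the benzyl group of the (S)-auxiliary, giving the (2S,3R) adduct with both C8'' and C7'' set in the threo (later 7''R,8''R) sense.

Step 17
Reactants: 26 aldol adduct
Product: 27 (1R,2R)-1-[4-(benzyloxy)-3,5-dimethoxyphenyl]-2-(4-{(1S,3aS,4R,6aS)-4-ArG-tetrahydro-1H,3H-furo[3,4-c]furan-1-yl}-2,6-dimethoxyphenoxy)propane-1,3-diol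
Conditions: LiBH4, THF, H2O (1 equiv), 0 °C
Reagents that add atoms: none
Why: reductive removal of the oxazolidinone auxiliary by borohydride turns the imide carbonyl into the C9'' primary alcohol at a temperature where retro-aldol cleavage should not compete.

Step 18
Reactants: 27 bis-benzyl ether
Product: 28 (1R,2R)-1-(4-hydroxy-3,5-dimethoxyphenyl)-2-(4-{(1S,3aS,4R,6aS)-4-(4-hydroxy-3-methoxyphenyl)tetrahydro-1H,3H-furo[3,4-c]furan-1-yl}-2,6-dimethoxyphenoxy)propane-1,3-diol (target)
Conditions: H2 (1 atm), 10% Pd/C, EtOAc–MeOH, rt, stopped at complete debenzylation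
Reagents that add atoms: none
Why: catalytic hydrogenolysis, in which the two aryl O–CH2Ph bonds should cleave much faster under neutral conditions than the dialkyl benzylic ethers of the furofuran or the benzylic alcohol.

Compound list
1 | (R)-4-benzyl-1,3-oxazolidin-2-one | O=C1N[C@H](Cc2ccccc2)CO1 | starting material
2 | methyl 4-chloro-4-oxobutanoate | COC(=O)CCC(Cl)=O | starting material
3 | methyl 4-[(4R)-4-benzyl-2-oxo-1,3-oxazolidin-3-yl]-4-oxobutanoate | COC(=O)CCC(=O)N1[C@H](Cc2ccccc2)COC1=O | intermediate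
4 | 4-(benzyloxy)-3-methoxybenzaldehyde | COc1cc(C=O)ccc1OCc1ccccc1 | starting material
5 | methyl (3R)-4-[(4R)-4-benzyl-2-oxo-1,3-oxazolidin-3-yl]-3-[(R)-[4-(benzyloxy)-3-methoxyphenyl](hydroxy)methyl]-4-oxobutanoate (syn-aldol adduct, not isolated) | COC(=O)C[C@H]([C@@H](O)c1ccc(OCc2ccccc2)c(OC)c1)C(=O)N1[C@H](Cc2ccccc2)COC1=O | intermediate
6 | (4R)-4-benzyl-3-{[(2R,3R)-2-[4-(benzyloxy)-3-methoxyphenyl]-5-oxooxolan-3-yl]carbonyl}-1,3-oxazolidin-2-one | COc1cc([C@@H]2OC(=O)C[C@H]2C(=O)N2[C@H](Cc3ccccc3)COC2=O)ccc1OCc1ccccc1 | intermediate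
7 | (2R,3R)-2-[4-(benzyloxy)-3-methoxyphenyl]-5-oxooxolane-3-carboperoxoic acid (not isolated) | COc1cc([C@@H]2OC(=O)C[C@H]2C(=O)OO)ccc1OCc1ccccc1 | intermediate
8 | (2R,3R)-2-[4-(benzyloxy)-3-methoxyphenyl]-5-oxooxolane-3-carboxylic acid | COc1cc([C@@H]2OC(=O)C[C@H]2C(O)=O)ccc1OCc1ccccc1 | intermediate
9 | (4S,5R)-5-[4-(benzyloxy)-3-methoxyphenyl]-4-(hydroxymethyl)oxolan-2-one | COc1cc([C@@H]2OC(=O)C[C@H]2CO)ccc1OCc1ccccc1 | intermediate
10 | 4-hydroxy-3,5-dimethoxybenzaldehyde | COc1cc(C=O)cc(OC)c1O | starting material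
11 | 3,5-dimethoxy-4-[(triisopropylsilyl)oxy]benzaldehyde | COc1cc(C=O)cc(OC)c1O[Si](C(C)C)(C(C)C)C(C)C | intermediate
12 | {3,5-dimethoxy-4-[(triisopropylsilyl)oxy]phenyl}methanol | COc1cc(CO)cc(OC)c1O[Si](C(C)C)(C(C)C)C(C)C | intermediate
13 | 3,5-dimethoxy-4-[(triisopropylsilyl)oxy]benzyl 2,2,2-trichloroacetimidate | COc1cc(COC(=N)C(Cl)(Cl)Cl)cc(OC)c1O[Si](C(C)C)(C(C)C)C(C)C | intermediate
14 | (4S,5R)-5-[4-(benzyloxy)-3-methoxyphenyl]-4-[({3,5-dimethoxy-4-[(triisopropylsilyl)oxy]benzyl}oxy)methyl]oxolan-2-one | COc1cc([C@@H]2OC(=O)C[C@H]2COCc2cc(OC)c(O[Si](C(C)C)(C(C)C)C(C)C)c(OC)c2)ccc1OCc1ccccc1 | intermediate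
15 | 3-(trifluoroacetyl) derivative of 14 (C3 epimers and enol, not isolated) | COc1cc([C@@H]2OC(=O)C(C(=O)C(F)(F)F)[C@H]2COCc2cc(OC)c(O[Si](C(C)C)(C(C)C)C(C)C)c(OC)c2)ccc1OCc1ccccc1 | intermediate
16 | (4S,5R)-5-[4-(benzyloxy)-3-methoxyphenyl]-3-diazo-4-[({3,5-dimethoxy-4-[(triisopropylsilyl)oxy]benzyl}oxy)methyl]oxolan-2-one | COc1cc([C@@H]2OC(=O)C(=[N+]=[N-])[C@H]2COCc2cc(OC)c(O[Si](C(C)C)(C(C)C)C(C)C)c(OC)c2)ccc1OCc1ccccc1 | intermediate
17 | (3R,3aS,6S,6aR)-3-[4-(benzyloxy)-3-methoxyphenyl]-6-{3,5-dimethoxy-4-[(triisopropylsilyl)oxy]phenyl}tetrahydro-1H,3H-furo[3,4-c]furan-1-one | COc1cc([C@@H]2OC(=O)[C@@H]3[C@H]2CO[C@@H]3c2cc(OC)c(O[Si](C(C)C)(C(C)C)C(C)C)c(OC)c2)ccc1OCc1ccccc1 | intermediate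
18 | (3R,3aS,6S,6aR)-3-[4-(benzyloxy)-3-methoxyphenyl]-6-{3,5-dimethoxy-4-[(triisopropylsilyl)oxy]phenyl}tetrahydro-1H,3H-furo[3,4-c]furan-1-ol (both anomers) | COc1cc([C@@H]2OC(O)[C@@H]3[C@H]2CO[C@@H]3c2cc(OC)c(O[Si](C(C)C)(C(C)C)C(C)C)c(OC)c2)ccc1OCc1ccccc1 | intermediate
19 | (1S,3aS,4R,6aS)-4-[4-(benzyloxy)-3-methoxyphenyl]-1-{3,5-dimethoxy-4-[(triisopropylsilyl)oxy]phenyl}tetrahydro-1H,3H-furo[3,4-c]furan | COc1cc([C@@H]2OC[C@@H]3[C@H]2CO[C@@H]3c2cc(OC)c(O[Si](C(C)C)(C(C)C)C(C)C)c(OC)c2)ccc1OCc1ccccc1 | intermediate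
20 | 4-{(1S,3aS,4R,6aS)-4-[4-(benzyloxy)-3-methoxyphenyl]tetrahydro-1H,3H-furo[3,4-c]furan-1-yl}-2,6-dimethoxyphenol | COc1cc([C@@H]2OC[C@@H]3[C@H]2CO[C@@H]3c2cc(OC)c(O)c(OC)c2)ccc1OCc1ccccc1 | intermediate
21 | (S)-4-benzyl-1,3-oxazolidin-2-one | O=C1N[C@@H](Cc2ccccc2)CO1 | starting material
22 | bromoacetyl bromide | BrCC(Br)=O | starting material
23 | (4S)-4-benzyl-3-(bromoacetyl)-1,3-oxazolidin-2-one | O=C(CBr)N1[C@@H](Cc2ccccc2)COC1=O | intermediate
24 | (4S)-4-benzyl-3-[(4-{(1S,3aS,4R,6aS)-4-[4-(benzyloxy)-3-methoxyphenyl]tetrahydro-1H,3H-furo[3,4-c]furan-1-yl}-2,6-dimethoxyphenoxy)acetyl]-1,3-oxazolidin-2-one | COc1cc([C@@H]2OC[C@@H]3[C@H]2CO[C@@H]3c2cc(OC)c(OCC(=O)N3[C@@H](Cc4ccccc4)COC3=O)c(OC)c2)ccc1OCc1ccccc1 | intermediate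
25 | 4-(benzyloxy)-3,5-dimethoxybenzaldehyde | COc1cc(C=O)cc(OC)c1OCc1ccccc1 | starting material
26 | (4S)-4-benzyl-3-[(2S,3R)-3-[4-(benzyloxy)-3,5-dimethoxyphenyl]-2-(4-{(1S,3aS,4R,6aS)-4-[4-(benzyloxy)-3-methoxyphenyl]tetrahydro-1H,3H-furo[3,4-c]furan-1-yl}-2,6-dimethoxyphenoxy)-3-hydroxypropanoyl]-1,3-oxazolidin-2-one | COc1cc([C@@H]2OC[C@@H]3[C@H]2CO[C@@H]3c2cc(OC)c(O[C@H](C(=O)N3[C@@H](Cc4ccccc4)COC3=O)[C@H](O)c3cc(OC)c(OCc4ccccc4)c(OC)c3)c(OC)c2)ccc1OCc1ccccc1 | intermediate
27 | (1R,2R)-1-[4-(benzyloxy)-3,5-dimethoxyphenyl]-2-(4-{(1S,3aS,4R,6aS)-4-[4-(benzyloxy)-3-methoxyphenyl]tetrahydro-1H,3H-furo[3,4-c]furan-1-yl}-2,6-dimethoxyphenoxy)propane-1,3-diol | COc1cc([C@@H]2OC[C@@H]3[C@H]2CO[C@@H]3c2cc(OC)c(O[C@H](CO)[C@H](O)c3cc(OC)c(OCc4ccccc4)c(OC)c3)c(OC)c2)ccc1OCc1ccccc1 | intermediate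
28 | (1R,2R)-1-(4-hydroxy-3,5-dimethoxyphenyl)-2-(4-{(1S,3aS,4R,6aS)-4-(4-hydroxy-3-methoxyphenyl)tetrahydro-1H,3H-furo[3,4-c]furan-1-yl}-2,6-dimethoxyphenoxy)propane-1,3-diol | COc1cc([C@@H]2OC[C@@H]3[C@H]2CO[C@@H]3c2cc(OC)c(O[C@H](CO)[C@H](O)c3cc(OC)c(O)c(OC)c3)c(OC)c2)ccc1O | target

Total step count: 18. Longest linear sequence: 14 steps (steps 1–4, 8–13 and 15–18); steps 5–7 and step 14 are side branches.

Steps most likely to fail

Step 10. The carbenoid may be diverted into 1,2-hydride shift from C8 (butenolide formation) or addition to the electron-rich rings, or the facial preference at C7' may erode so that exo aryl product forms alongside. The fallback closes the same ring by C–O bond formation with hydride delivery; it sets out from 9 and comes back at 17. Silylation of 9 (TBSCl, imidazole, DMF) would give (4S,5R)-5-ArG-4-{[(tert-butyldimethylsilyl)oxy]methyl}oxolan-2-one F1. Its lithium enolate (LDA, THF, −78 °C) would add to aldehyde 11 trans to the C9 arm to give the aldol (3S,4S,5R)-3-[ArS(hydroxy)methyl] lactone F2 as a mixture of carbinol epimers. Dess–Martin oxidation would give the 3-(ArS-carbonyl) lactone F3, a β-keto lactone whose C8' centre epimerises freely. Et3SiH with catalytic BiBr3 in MeCN (reductive etherification of a silyloxy ketone) would remove the TBS group and close the bicyclic hemiketal F4, which only the cis-fused C8' epimer can form. The derived benzylic oxocarbenium ion should then be reduced by hydride delivery to the convex face, placing the aryl group endo and giving 17.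

Step 12. The Lewis acid may ionise the benzylic C7'–O or C7–O bond, which would epimerise the endo aryl group or lead to reductive ring opening. The fallback removes the anomeric oxygen by a radical path without acid; it sets out from 18 and comes back at 19. Lactol 18 with 1,1'-thiocarbonyldiimidazole (DMAP cat., CH2Cl2, rt) would give the O-(imidazol-1-ylcarbonothioyl) lactol F5. Bu3SnH and AIBN in toluene at 80 °C, with a high stannane concentration (Barton–McCombie deoxygenation at the anomeric carbon), should reduce the C9' radical to CH2 before it can fragment, giving 19.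

Step 8. The benzylic cation may alkylate the electron-rich guaiacyl ring, the imidate may rearrange to the N-benzyl trichloroacetamide, or the acid may trigger translactonisation of 9. The fallback forms the ether from the aldehyde oxidation level; it sets out from 9 and 11 and comes back at 14. Silylation of 9 (TMSCl, Et3N, CH2Cl2) would give (4S,5R)-5-ArG-4-{[(trimethylsilyl)oxy]methyl}oxolan-2-one F6. F6 and aldehyde 11 with Et3SiH and catalytic TMSOTf in CH2Cl2 at −78 °C (reductive etherification through the mixed oxocarbenium ion) should give 14 directly, without compounds 12 and 13.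

Further compounds
F1 | step 10 | (4S,5R)-5-[4-(benzyloxy)-3-methoxyphenyl]-4-{[(tert-butyldimethylsilyl)oxy]methyl}oxolan-2-one | COc1cc([C@@H]2OC(=O)C[C@H]2CO[Si](C)(C)C(C)(C)C)ccc1OCc1ccccc1
F2 | step 10 | (3S,4S,5R)-5-[4-(benzyloxy)-3-methoxyphenyl]-4-{[(tert-butyldimethylsilyl)oxy]methyl}-3-[{3,5-dimethoxy-4-[(triisopropylsilyl)oxy]phenyl}(hydroxy)methyl]oxolan-2-one (carbinol epimers) | COc1cc([C@@H]2OC(=O)[C@H](C(O)c3cc(OC)c(O[Si](C(C)C)(C(C)C)C(C)C)c(OC)c3)[C@H]2CO[Si](C)(C)C(C)(C)C)ccc1OCc1ccccc1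
F3 | step 10 | (4S,5R)-5-[4-(benzyloxy)-3-methoxyphenyl]-4-{[(tert-butyldimethylsilyl)oxy]methyl}-3-{3,5-dimethoxy-4-[(triisopropylsilyl)oxy]benzoyl}oxolan-2-one (C3 epimers and enol) | COc1cc([C@@H]2OC(=O)C(C(=O)c3cc(OC)c(O[Si](C(C)C)(C(C)C)C(C)C)c(OC)c3)[C@H]2CO[Si](C)(C)C(C)(C)C)ccc1OCc1ccccc1
F4 | step 10 | (3R,3aS,6aR)-3-[4-(benzyloxy)-3-methoxyphenyl]-6-{3,5-dimethoxy-4-[(triisopropylsilyl)oxy]phenyl}-6-hydroxytetrahydro-1H,3H-furo[3,4-c]furan-1-one (hemiketal, not isolated) | COc1cc([C@@H]2OC(=O)[C@@H]3[C@H]2COC3(O)c2cc(OC)c(O[Si](C(C)C)(C(C)C)C(C)C)c(OC)c2)ccc1OCc1ccccc1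
F5 | step 12 | O-[(3R,3aS,6S,6aR)-3-[4-(benzyloxy)-3-methoxyphenyl]-6-{3,5-dimethoxy-4-[(triisopropylsilyl)oxy]phenyl}tetrahydro-1H,3H-furo[3,4-c]furan-1-yl] 1H-imidazole-1-carbothioate | COc1cc([C@@H]2OC(OC(=S)n3ccnc3)[C@@H]3[C@H]2CO[C@@H]3c2cc(OC)c(O[Si](C(C)C)(C(C)C)C(C)C)c(OC)c2)ccc1OCc1ccccc1
F6 | step 8 | (4S,5R)-5-[4-(benzyloxy)-3-methoxyphenyl]-4-{[(trimethylsilyl)oxy]methyl}oxolan-2-one | COc1cc([C@@H]2OC(=O)C[C@H]2CO[Si](C)(C)C)ccc1OCc1ccccc1
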